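**Retrosynthetic overview**
- The target is released in one reductive operation from a tris-imide that also carries three 4-nitrobenzoates and two aryl acetates. Its three erythro arylglycerol units come from three Evans syn-aldol C7–C8 bond formations followed by one threefold Mitsunobu inversion at C7.
- Inner and outer guaiacyl units are joined through a vanillin ether that is aldehyde and imide at once, so the chain grows aldol, enolisation, aldol without protecting groups. The imide arms are attached to the core by phenol alkylation.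
- Core: (−)-syringaresinol. Both tetrahydrofuran rings close in one event from a C8–C8′-coupled bis-quinone methide, formed by phenoxyl-radical dimerisation of sinapyl alcohol that is generated in the same flask from 4-allyl-2,6-dimethoxyphenol through its vinyl quinone methide. One chromatographic resolution fixes the absolute configuration.
- Ring order: the two furofuran rings together in step 1. No other ring is made; all aromatic rings are bought.

Assumption: both enantiomers of 4-benzyl-3-(chloroacetyl)oxazolidin-2-one are catalogue compounds, and levorotatory syringaresinol is the (7R,7′R,8S,8′S) form encoded in the target SMILES.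

**Route**

Step 1
Reactants: 1 4-allyl-2,6-dimethoxyphenol (2 equiv)
Product: 5 racemic syringaresinol, via vinyl quinone methide 2 (not isolated), via sinapyl alcohol 3 (not isolated), via bis-quinone methide 4 (not isolated)
Conditions: Ag2O, CH2Cl2, 20 °C; filter, evaporate; acetone–H2O (4:1), cat. HCl, 20 °C; then FeCl3·6H2O, 0 → 20 °C
Reagents that add atoms: water (2 equiv), O
Why: Proposed new method: a one-flask telescoping of three individually known events in which two molecules of 1 and two of water make one molecule of 5, namely Ag2O dehydrogenation of the 4-allylphenol to its vinyl quinone methide, acid-catalysed 1,8-addition of water to give the conjugated sinapyl alcohol, and one-electron phenol oxidation by FeCl3, after which two phenoxyl radicals couple C8–C8′ in the threo sense and each CH2OH adds 5-exo to the opposite quinone methide from the convex face, so the cis ring fusion and both exo aryl groups (four stereocentres, racemic) are set in the ring-forming event; the closest known reaction type is the biomimetic oxidative β–β dimerisation of isolated sinapyl alcohol.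

Step 2
Reactants: 5 racemic syringaresinol
Product: 6 (−)-syringaresinol, the (7R,7′R,8S,8′S) enantiomer
Conditions: preparative SFC, cellulose tris(3,5-dimethylphenylcarbamate) phase, CO2–MeOH, 35 °C
Reagents that add atoms: none
Why: Chromatographic resolution on a chiral stationary phase separates the two enantiomers of this rigid C2-symmetric bis-phenol without any bond change, the levorotatory fraction being the (7R,7′R,8S,8′S) antipode whose four stereocentres are not touched again.

Step 3
Reactants: 6 (−)-syringaresinol; 7 4-benzyl-3-(chloroacetyl)oxazolidin-2-one (2 equiv, enantiomer chosen for the (2S,3R) core arms of 12 and 14)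
Product: 8 bis-imide, (−)-syringaresinol with both phenolic oxygens carrying CH2C(=O)–(4-benzyl-2-oxooxazolidin-3-yl)
Conditions: K2CO3, DMF, 25 °C
Reagents that add atoms: none
Why: Twofold Williamson ether synthesis in which each of the two phenoxides displaces chloride from one molecule of the activated α-chloro imide by SN2 faster than it attacks the imide carbonyls, with no stereocentre involved.

Step 4
Reactants: 9 vanillin; 10 4-benzyl-3-(chloroacetyl)oxazolidin-2-one (the antipode that furnishes the (2R,3S) outer unit of 14)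
Product: 11 4-benzyl-3-[(4-formyl-2-methoxyphenoxy)acetyl]oxazolidin-2-one
Conditions: K2CO3, DMF, 25 °C
Reagents that add atoms: none
Why: Williamson ether synthesis of the vanillin phenoxide with the α-chloro imide, leaving the aldehyde and the auxiliary stereocentre untouched.

Step 5
Reactants: 8 bis-imide; 11 aldehyde–imide
Product: 12 mono-syn-aldol adduct, 8 in which one OCH2C(=O)Xc arm has become O–CH[C(=O)Xc]–CH(OH)–Ar with (2S,3R) configuration (Xc = auxiliary from 7; Ar = 3-methoxy-4-[2-(4-benzyl-2-oxooxazolidin-3-yl)-2-oxoethoxy]phenyl), the other arm unchanged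
Conditions: Bu2BOTf (1.0 equiv), iPr2NEt, CH2Cl2, 0 °C; add 11 (0.9 equiv), −78 → 0 °C; MeOH, pH 7 buffer
Reagents that add atoms: none
Why: Evans syn-aldol in which one equivalent of Bu2BOTf gives the Z-boron enolate of one arm, which adds to the aldehyde through a chair Zimmerman–Traxler transition state on the face opposite the benzyl group of the auxiliary, setting C8 in its final configuration and C7 as the syn (threo) epimer, while the imide of 11 stays un-enolised because no free boron triflate remains and unreacted 8 is recovered and recycled.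

Step 6
Reactants: 12 mono-syn-aldol adduct; 13 vanillin acetate (2 equiv)
Product: 14 tris-syn-aldol adduct, 12 in which the second core arm is O–CH[C(=O)Xc]–CH(OH)–(4-acetoxy-3-methoxyphenyl) with (2S,3R) configuration and the pendant OCH2C(=O)Xc′ arm is O–CH[C(=O)Xc′]–CH(OH)–(4-acetoxy-3-methoxyphenyl) with (2R,3S) configuration (Xc′ = auxiliary from 10)
Conditions: Bu2BOTf (3.3 equiv), iPr2NEt, CH2Cl2, 0 °C; add 13 (slight excess), −78 → 0 °C; MeOH, pH 7 buffer
Reagents that add atoms: none
Why: Double Evans syn-aldol in which both remaining CH2 imides become Z-boron enolates (the free hydroxyl being masked in the flask as its dibutylborinate) and each adds to one molecule of vanillin acetate through a chair transition state under control of its own auxiliary, the enantiomeric auxiliary Xc′ delivering the mirror-image syn pair needed for the outer unit.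

Step 7
Reactants: 14 tris-syn-aldol adduct
Product: 15 tris(4-nitrobenzoate) of 14 with all three carbinol carbons inverted, (2S,3S) at both core arms and (2R,3R) at the outer unit
Conditions: PPh3, DIAD, 4-nitrobenzoic acid (6 equiv each), toluene–THF, −20 → 20 °C
Reagents that add atoms: 4-nitrobenzoic acid (3 equiv), O=C(O)c1ccc(cc1)[N+](=O)[O-]
Why: Threefold Mitsunobu reaction in which each benzylic oxyphosphonium ion is displaced by 4-nitrobenzoate with SN2 inversion, converting the three syn (threo) carbinols into the anti (erythro) configuration of the target while the adjacent C8 centres, shielded from enolisation by allylic strain in the imide, are untouched.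

Step 8
Reactants: 15 tris(4-nitrobenzoate)
Product: 16 target, (7R,7′R,8S,8′S)-syringaresinol whose one phenolic oxygen carries a (7S,8R)-guaiacylglycerol-8-yl unit that is itself 4-O-linked to a (7R,8S)-guaiacylglycerol-8-yl unit, and whose other phenolic oxygen carries a (7S,8R)-guaiacylglycerol-8-yl unit (all three erythro)
Conditions: LiBH4 (excess), THF–MeOH, 0 → 20 °C; aq. NH4Cl
Reagents that add atoms: none
Why: Global hydride reduction in which LiBH4 reduces the three N-acyl oxazolidinones to primary alcohols and cleaves the three nitrobenzoates and two aryl acetates reductively, without touching any stereocentre, the nitro groups or the furofuran.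

**Compound list**

1 | 4-allyl-2,6-dimethoxyphenol | COc1cc(CC=C)cc(OC)c1O | starting material
2 | 2,6-dimethoxy-4-(prop-2-en-1-ylidene)cyclohexa-2,5-dien-1-one (vinyl quinone methide) | C=CC=C1C=C(OC)C(=O)C(OC)=C1 | intermediate
3 | (E)-sinapyl alcohol | COc1cc(/C=C/CO)cc(OC)c1O | intermediate
4 | racemic threo (C2-symmetric) 2,3-bis[(3,5-dimethoxy-4-oxocyclohexa-2,5-dien-1-ylidene)methyl]butane-1,4-diol (bis-quinone methide, both enantiomers given) | OC[C@@H](C=C1C=C(OC)C(=O)C(OC)=C1)[C@@H](CO)C=C1C=C(OC)C(=O)C(OC)=C1.OC[C@H](C=C1C=C(OC)C(=O)C(OC)=C1)[C@H](CO)C=C1C=C(OC)C(=O)C(OC)=C1 | intermediate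
5 | racemic syringaresinol (cis-fused furofuran, both aryl groups exo; both enantiomers given) | COc1cc(cc(OC)c1O)[C@@H]1OC[C@@H]2[C@H]1CO[C@H]2c1cc(OC)c(O)c(OC)c1.COc1cc(cc(OC)c1O)[C@H]1OC[C@H]2[C@@H]1CO[C@@H]2c1cc(OC)c(O)c(OC)c1 | intermediate
6 | (−)-syringaresinol, (7R,7′R,8S,8′S) | COc1cc(cc(OC)c1O)[C@@H]1OC[C@@H]2[C@H]1CO[C@H]2c1cc(OC)c(O)c(OC)c1 | intermediate
7 | 4-benzyl-3-(chloroacetyl)oxazolidin-2-one (one enantiomer; the structures here and below do not show the hand of either auxiliary) | O=C1OCC(Cc2ccccc2)N1C(=O)CCl | starting material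
8 | bis-imide: (−)-syringaresinol 4,4′-bis-O-[2-(4-benzyl-2-oxooxazolidin-3-yl)-2-oxoethyl] ether | COc1cc(cc(OC)c1OCC(=O)N1C(=O)OCC1Cc1ccccc1)[C@@H]1OC[C@@H]2[C@H]1CO[C@H]2c1cc(OC)c(OCC(=O)N2C(=O)OCC2Cc2ccccc2)c(OC)c1 | intermediate
9 | vanillin | COc1cc(C=O)ccc1O | starting material
10 | 4-benzyl-3-(chloroacetyl)oxazolidin-2-one (enantiomer of 7) | O=C1OCC(Cc2ccccc2)N1C(=O)CCl | starting material
11 | 4-benzyl-3-[(4-formyl-2-methoxyphenoxy)acetyl]oxazolidin-2-one | COc1cc(C=O)ccc1OCC(=O)N1C(=O)OCC1Cc1ccccc1 | intermediate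
12 | mono-syn-aldol adduct: one core arm (2S,3R)-2-aryloxy-3-hydroxy-3-aryl-propanoyl imide with pendant imide, other arm unchanged | COc1cc(ccc1OCC(=O)N1C(=O)OCC1Cc1ccccc1)[C@@H](O)[C@@H](C(=O)N1C(=O)OCC1Cc1ccccc1)Oc1c(OC)cc(cc1OC)[C@@H]1OC[C@@H]2[C@H]1CO[C@H]2c1cc(OC)c(OCC(=O)N2C(=O)OCC2Cc2ccccc2)c(OC)c1 | intermediate
13 | vanillin acetate (4-formyl-2-methoxyphenyl acetate) | COc1cc(C=O)ccc1OC(C)=O | starting material
14 | tris-syn-aldol adduct: core arms (2S,3R), outer unit (2R,3S), two aryl acetates | COc1cc(ccc1OC(C)=O)[C@H](O)[C@H](C(=O)N1C(=O)OCC1Cc1ccccc1)Oc1ccc(cc1OC)[C@@H](O)[C@@H](C(=O)N1C(=O)OCC1Cc1ccccc1)Oc1c(OC)cc(cc1OC)[C@@H]1OC[C@@H]2[C@H]1CO[C@H]2c1cc(OC)c(O[C@H](C(=O)N2C(=O)OCC2Cc2ccccc2)[C@H](O)c2ccc(OC(C)=O)c(OC)c2)c(OC)c1 | intermediate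
15 | tris(4-nitrobenzoate) with inverted carbinols: core arms (2S,3S), outer unit (2R,3R) | COc1cc(ccc1OC(C)=O)[C@@H](OC(=O)c1ccc(cc1)[N+](=O)[O-])[C@H](C(=O)N1C(=O)OCC1Cc1ccccc1)Oc1ccc(cc1OC)[C@H](OC(=O)c1ccc(cc1)[N+](=O)[O-])[C@@H](C(=O)N1C(=O)OCC1Cc1ccccc1)Oc1c(OC)cc(cc1OC)[C@@H]1OC[C@@H]2[C@H]1CO[C@H]2c1cc(OC)c(O[C@H](C(=O)N2C(=O)OCC2Cc2ccccc2)[C@@H](OC(=O)c2ccc(cc2)[N+](=O)[O-])c2ccc(OC(C)=O)c(OC)c2)c(OC)c1 | intermediate
16 | CNP0316493.2: (7R,7′R,8S,8′S)-syringaresinol bearing on one phenol a (7S,8R)-guaiacylglycerol-8-yl unit 4-O-linked to a (7R,8S)-guaiacylglycerol-8-yl unit, and on the other phenol a (7S,8R)-guaiacylglycerol-8-yl unit | COc1cc([C@@H](O)[C@H](CO)Oc2ccc([C@H](O)[C@@H](CO)Oc3c(OC)cc([C@@H]4OC[C@@H]5[C@H]4CO[C@H]5c4cc(OC)c(O[C@H](CO)[C@@H](O)c5ccc(O)c(OC)c5)c(OC)c4)cc3OC)cc2OC)ccc1O | target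

**Totals and fallbacks**

Total step count: 8. Longest linear sequence: 7 (steps 1, 2, 3, 5, 6, 7, 8); step 4 is a one-step side branch.

Steps most likely to fail:

Step 1 (untested one-flask cascade). The fallback sets out from 1 and comes back at 5. 1 is dehydrogenated with DDQ (2.2 equiv) in wet dioxane, which takes the same vinyl quinone methide through to crystalline (E)-sinapaldehyde F1. F1 is reduced with NaBH4 in EtOH to sinapyl alcohol 3, this time isolated and purified. Two molecules of 3 are then dimerised with FeCl3·6H2O in aqueous acetone to 5.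

Step 5 (statistical mono-aldol on a C2-symmetric bis-imide; at most about half of 8 is converted to 12 per pass). The fallback sets out from 6 and comes back at 12, telling the two arms apart before any aldol. 6 is mono-alkylated with 7 (0.9 equiv, K2CO3, DMF; unreacted 6 and the by-product 8 both re-enter the route) to give the mono-imide phenol F2. The boron enolate of F2 (2.2 equiv Bu2BOTf, iPr2NEt, the phenol masked in the flask as its borinate) adds to 11 to give the syn-adduct phenol F3. Alkylation of the remaining phenol of F3 with 7 (K2CO3, acetone, 20 °C) gives 12; the base-sensitivity of the β-hydroxy imide is the risk of this variant.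

Step 7 (threefold Mitsunobu inversion; risks are dehydration to the α-aryloxy acrylimide and SN1 leakage at the p-alkoxybenzylic centre). The fallback sets out from 6 and comes back at 16, making the erythro carbinols directly by an open-transition-state anti-aldol of the boron enolate with an Et2AlCl-complexed aldehyde. That variant uses the other enolate face, so the enantiomeric auxiliaries are needed, those that furnish the (2S,3S) core arms and the (2R,3R) outer unit. 6 and two equivalents of 10 (K2CO3, DMF) give the bis-imide F4. 9 and 7 give the aldehyde–imide F5. The mono-enolate of F4 (1.0 equiv Bu2BOTf, iPr2NEt) added to F5 precomplexed with Et2AlCl gives the anti mono-adduct F6. Enolisation of both remaining imides of F6 and addition to two equivalents of 13 precomplexed with Et2AlCl gives the tris-anti-adduct F7, which already has the erythro configuration at all three units. LiBH4 then gives 16 directly.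

**Further compounds**

F1 | step 1 | (E)-sinapaldehyde | COc1cc(/C=C/C=O)cc(OC)c1O
F2 | step 5 | (−)-syringaresinol mono-O-[2-(4-benzyl-2-oxooxazolidin-3-yl)-2-oxoethyl] ether | COc1cc(cc(OC)c1OCC(=O)N1C(=O)OCC1Cc1ccccc1)[C@@H]1OC[C@@H]2[C@H]1CO[C@H]2c1cc(OC)c(O)c(OC)c1
F3 | step 5 | syn-aldol adduct (2S,3R) of F2 with 11, second syringyl phenol free | COc1cc(ccc1OCC(=O)N1C(=O)OCC1Cc1ccccc1)[C@@H](O)[C@@H](C(=O)N1C(=O)OCC1Cc1ccccc1)Oc1c(OC)cc(cc1OC)[C@@H]1OC[C@@H]2[C@H]1CO[C@H]2c1cc(OC)c(O)c(OC)c1
F4 | step 7 | (−)-syringaresinol 4,4′-bis-O-[2-(4-benzyl-2-oxooxazolidin-3-yl)-2-oxoethyl] ether (diastereomer of 8, with both auxiliaries of the opposite hand) | COc1cc(cc(OC)c1OCC(=O)N1C(=O)OCC1Cc1ccccc1)[C@@H]1OC[C@@H]2[C@H]1CO[C@H]2c1cc(OC)c(OCC(=O)N2C(=O)OCC2Cc2ccccc2)c(OC)c1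
F5 | step 7 | 4-benzyl-3-[(4-formyl-2-methoxyphenoxy)acetyl]oxazolidin-2-one (enantiomer of 11) | COc1cc(C=O)ccc1OCC(=O)N1C(=O)OCC1Cc1ccccc1
F6 | step 7 | anti mono-aldol adduct (2S,3S) of F4 with F5, other arm unchanged | COc1cc(ccc1OCC(=O)N1C(=O)OCC1Cc1ccccc1)[C@H](O)[C@@H](C(=O)N1C(=O)OCC1Cc1ccccc1)Oc1c(OC)cc(cc1OC)[C@@H]1OC[C@@H]2[C@H]1CO[C@H]2c1cc(OC)c(OCC(=O)N2C(=O)OCC2Cc2ccccc2)c(OC)c1
F7 | step 7 | tris-anti-aldol adduct: core arms (2S,3S), outer unit (2R,3R), two aryl acetates | COc1cc(ccc1OC(C)=O)[C@@H](O)[C@H](C(=O)N1C(=O)OCC1Cc1ccccc1)Oc1ccc(cc1OC)[C@H](O)[C@@H](C(=O)N1C(=O)OCC1Cc1ccccc1)Oc1c(OC)cc(cc1OC)[C@@H]1OC[C@@H]2[C@H]1CO[C@H]2c1cc(OC)c(O[C@H](C(=O)N2C(=O)OCC2Cc2ccccc2)[C@@H](O)c2ccc(OC(C)=O)c(OC)c2)c(OC)c1
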